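Compound numbers refer to the steps and to the compound list that follows them. In the naphthalene intermediates, ring A is the ring that carries the ester or methyl group and the peri oxygen, and ring B is the ring that carries the benzyloxy group.

## Analysis of the target

Target 21 is (R)-3′-hydroxy-2-(2-hydroxyethyl)-7-methoxy-7′-methylspiro[isoindoline-1,2′-naphtho[1,8-bc]furan]-3-one. A 7-methoxyisoindolin-3-one (an anisole ring fused to a γ-lactam whose nitrogen carries a 2-hydroxyethyl chain) and a 2H-naphtho[1,8-bc]furan (a five-membered ether ring bridging the peri positions of a naphthalene with a free hydroxyl at C3′ and a methyl group at C7′) share one carbon. That carbon (C1 = C2′) is the only stereocentre. It carries nitrogen, oxygen and two different aryl carbons, so nothing in the molecule can relay its configuration and it must be set by a catalyst or by resolution. It is an N-acyl N,O-ketal between two arenes, so acid can ionize its C–O bond to a stabilised cation and racemize it. The free side-chain alcohol could re-close on that cation to an oxazolidine, and under strong base the C3′ phenol could open the ketal through a quinone methide. The last steps therefore have to run near neutrality. The synthesis is hard because the fully substituted carbon joins two arenes that are each substituted at both ortho positions (methoxy and lactam carbonyl on one, hydroxyl and the peri oxygen on the other). The strategy rests on two features. First, C7a, the benzene carbon bearing the spiro carbon, lies between C7 (methoxy) and C3a (lactam carbonyl), which is the position that a 3-methoxybenzamide lithiates under the joint direction of both groups. Second, the spiro carbon, bound to C2a′ and through O1′ to the peri carbon C8a′, has the connectivity and oxidation level of the carbonyl carbon of an 8-hydroxy-1-naphthoic acid lactone.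

## Retrosynthetic reasoning

**Protecting groups (21 ⇐ 20 ⇐ 19).** The last two operations only remove groups. The benzyl ether on the C3′ oxygen comes off last, from 20, by neutral hydrogenolysis, because an alkylated oxygen at that position cannot open the ketal through a quinone methide. The silyl ether of the side chain is removed one step earlier, from 19, with buffered fluoride. Neither step touches the stereocentre.

**Spiro C–O bond (19 ⇐ 18).** The bond between the spiro carbon and the peri oxygen is cut. Ionization of the tertiary carbinol of 18 gives a planar, doubly aryl-stabilised cationic centre next to nitrogen with the peri hydroxyl within bonding distance, so a chiral Brønsted acid paired with that cation can decide which face the oxygen takes. Because the carbinol centre is erased, 18 may be racemic, and no earlier step carries a stereochemical demand. The forward reaction has to outrun uncatalysed closure and keep the other oxygens out: the side-chain oxygen is silylated (it would otherwise close to an oxazolidine) and the C2 naphthol oxygen is benzylated.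

**Aryl–carbon and carbon–nitrogen bonds (18 ⇐ 15 + 12).** Two bonds at the future spiro carbon are cut together, the one to the anisole carbon and the one to nitrogen. The anisole carbon is the doubly activated metalation site of amide 15, and the carbinol carbon is the carbonyl carbon of peri lactone 12. A single addition to the lactone gives the ketone oxidation level and frees the peri naphthol needed for the next step. Cutting on the naphthalene side instead would require a naphthyl nucleophile and a phthalimide-type electrophile with two non-equivalent carbonyl groups; the chosen cut avoids that choice. The forward reaction must metalate 15 at nitrogen and at C2, add once to 12, open the lactone and close the lactam.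

**Amide bond (15 ⇐ 13 + 14).** Amide 15 is cut at the acyl–nitrogen bond into acid chloride 13 and silyl-protected amine 14, so the nucleophilic arm is one step from commercial material.

**Lactone carbonyl (12 ⇐ 9 ⇐ 8).** The bond between naphthalene C1 and the lactone carbonyl carbon is cut, and the carbonyl carbon is traced to a carbonate on the peri oxygen of bromide 9. Bromine–lithium exchange places a carbanion next to its own electrophile, so the acyl group is transferred from oxygen to carbon within the molecule and no external one-carbon electrophile has to reach a crowded aryllithium. Carbonate 9 comes from naphthol 8 by O-acylation.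

**Methyl group and bromine (8 ⇐ 7 ⇐ 6 ⇐ 5 ⇐ 4).** The methyl group of 8 is the reduced form of the ester of 5, by way of alcohol 6 and benzylic bromide 7. The bromine is introduced at the stage of 4, where ring A is deactivated by its ester and acetoxy groups, so the only activated position is the α-carbon of ring B next to the benzyloxy group. That is the carbon that must later carry the lactone carbonyl.

**Naphthalene ring A (4 ⇐ 3 ⇐ 1 + 2).** Ring A is cut back to aldehyde 1 and succinate 2 through half-ester 3. The annulation places the three substituents correctly without any regiochemical choice: the ester becomes the methyl group, the acid carbonyl becomes the peri oxygen, and the para benzyloxy group of 1 ends up next to the α-carbon that is brominated.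

## Alternatives that were turned down

**Alternative 1:** The oxygenated ring of the naphthalene and the diaryl ketone are built in one benzannulation. An ortho-alkynylbenzaldehyde, methyl 2-{[2-(benzyloxy)-6-formyl-4-methylphenyl]ethynyl}-3-methoxybenzoate A2, is activated by AuCl3 to a benzopyrylium ion that takes up benzyloxyethyne A3 in a [4+2] process. Loss of the oxygen bridge gives keto ester A1, methyl 2-{[2,8-bis(benzyloxy)-6-methylnaphthalen-1-yl]carbonyl}-3-methoxybenzoate, which an amine would then convert to the hydroxylactam.
- For it: the most crowded bond, between the ketone carbon and the naphthalene, is never made by adding a hindered carbanion to a hindered carbonyl. The polarity of the ynol ether matches the required regiochemistry, and the ring and the ketone arise together under catalytic conditions. On these points it is stronger than the chosen route.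
- Against it: A2 needs a Sonogashira union of two partners that are each flanked on both sides, and the halogenated benzyloxy-methyl-benzaldehyde it requires is itself a multistep target. The ortho ester of A2 can attack the gold-activated alkyne in competition with the aldehyde and give an isocoumarin. A3 is a labile ynol ether. A1 still has to be condensed with an amine at a very hindered ketone.
- Comparison: the chosen strategy puts nitrogen in place before the carbon–carbon bond is made, so the lactam closes in the same operation, and it reaches its precursors by classical reactions with no regiochemical ambiguity.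

**Alternative 2:** The two arenes arrive already joined in a benz[a]anthracene-7,12-dione, 1-(benzyloxy)-11-methoxy-3-methylbenz[a]anthracene-7,12-dione A5. A peracid is meant to insert oxygen between C7 and C6a, giving the seven-membered keto lactone A4. An amino alcohol would then open the aryl ester to the amide, release the naphthol and close onto the remaining ketone.
- For it: the late stage is more economical than in the chosen route. One aminolysis forms the amide, unveils the C3′ hydroxyl without a protecting group and sets up the hydroxylactam, and no bond between the two aryl units has to be formed.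
- Against it: Baeyer–Villiger oxidation of anthraquinone-type carbonyls is sluggish, and four insertions are possible (two carbonyls, two migrating groups each) of which one is productive. The forcing peracid conditions would also attack the electron-rich methyl- and benzyloxy-substituted naphthalene. A5 is a tetracyclic target whose preparation costs about as many steps as the whole chosen route. The stereocentre is still set in the same way afterwards.
- Comparison: in the chosen strategy the carbon that becomes the spiro centre and the oxygen that ends on the naphthalene are fixed by the construction of 12, not by a migratory preference.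

**Alternative 3:** The anisole ring and the lactam are built last around a preformed ketal carbon. The furyl N,O-ketal A7 (a secondary amine bearing a 3-methoxyfuran-2-yl group on the spiro carbon) is N-acryloylated. The acrylamide adds across the furan in an intramolecular Diels–Alder reaction, and base opens the oxygen bridge and dehydrates to the arene, giving A6, which is identical with 19.
- For it: the crowded aryl–carbon bond is made with a small furan instead of a doubly flanked benzene nucleophile, and one cascade forms two carbon–carbon bonds and two rings and lands two steps from the target. On the steric point it is stronger than the chosen route.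
- Against it: A7 is a ketal of a secondary amine with no acyl group on nitrogen and an electron-rich furan on carbon. It can open to the ketimine and naphthol, so its configuration is far less secure than that of 19, and the acid released on acylation would promote that opening. The nitrogen to be acylated sits on a fully substituted carbon. The cycloaddition closes a five-membered lactam through a three-atom tether, which is strained and reversible until aromatization.
- Comparison: the chosen strategy creates the stereocentre directly as a configurationally robust N-acyl ketal, from two simple aromatic pieces.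

Key step: step 10

Assumption: the sense of induction of the chiral phosphoric acid in step 11 cannot be derived with confidence; the enantiomer that proves to favour the (R)-ketal is meant.

## Route

Step 1
Reactants: 1 4-(benzyloxy)benzaldehyde; 2 diethyl succinate
Product: 3 (E)-4-[4-(benzyloxy)phenyl]-3-(ethoxycarbonyl)but-3-enoic acid
Conditions: KOt-Bu (1.2 equiv), t-BuOH, reflux; then aq. HCl
Reagents that add atoms: none
Why: Stobbe condensation: the succinate enolate adds to the aldehyde, the alkoxide lactonizes onto the second ester and base-induced ring opening gives the half-ester carboxylate. Elimination places the aryl group trans to the ester (E), which is the geometry the ring closure needs, and the benzyl ether is inert to alkoxide.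

Step 2
Reactants: 3 (E)-4-[4-(benzyloxy)phenyl]-3-(ethoxycarbonyl)but-3-enoic acid
Product: 4 ethyl 4-acetoxy-6-(benzyloxy)-2-naphthoate
Conditions: Ac2O, NaOAc, 140 °C
Reagents that add atoms: acetic anhydride, CC(=O)OC(C)=O
Why: The mixed anhydride acylates the ortho carbon of the aryl ring (intramolecular Friedel–Crafts acylation, the cyclization stage of the Stobbe naphthol synthesis), and the resulting naphthol is acetylated in the same pot. The two ortho positions of the para-substituted ring are equivalent, so one naphthalene results.

Step 3
Reactants: 4 ethyl 4-acetoxy-6-(benzyloxy)-2-naphthoate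
Product: 5 ethyl 4-acetoxy-6-(benzyloxy)-5-bromo-2-naphthoate
Conditions: N-bromosuccinimide (1.05 equiv), MeCN, 0 °C to rt, dark
Reagents that add atoms: N-bromosuccinimide, O=C1CCC(=O)N1Br
Why: Electrophilic aromatic bromination: C5 is the α-position ortho to the benzyloxy group (the counterpart of C1 of a 2-alkoxynaphthalene), while ring A is deactivated by the ester and the acetoxy group. No benzylic methyl group is present yet, so side-chain bromination cannot compete.

Step 4
Reactants: 5 ethyl 4-acetoxy-6-(benzyloxy)-5-bromo-2-naphthoate
Product: 6 7-(benzyloxy)-8-bromo-3-(hydroxymethyl)naphthalen-1-ol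
Conditions: i-Bu2AlH (5 equiv), CH2Cl2, −78 to 0 °C; aq. potassium sodium tartrate
Reagents that add atoms: none
Why: Aluminium hydride reduction takes the ethyl ester to the primary alcohol and cleaves the aryl acetate reductively. The aryl bromide and the benzyl ether do not react with i-Bu2AlH at this temperature.

Step 5
Reactants: 6 7-(benzyloxy)-8-bromo-3-(hydroxymethyl)naphthalen-1-ol
Product: 7 7-(benzyloxy)-8-bromo-3-(bromomethyl)naphthalen-1-ol
Conditions: CBr4 (1.2 equiv), PPh3 (1.2 equiv), CH2Cl2, 0 °C
Reagents that add atoms: carbon tetrabromide, BrC(Br)(Br)Br
Why: Appel reaction: the primary benzylic alcohol is activated as an alkoxyphosphonium ion and displaced by bromide, whereas the naphthol oxygen cannot be displaced from an aromatic carbon. The product is used without storage.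

Step 6
Reactants: 7 7-(benzyloxy)-8-bromo-3-(bromomethyl)naphthalen-1-ol
Product: 8 7-(benzyloxy)-8-bromo-3-methylnaphthalen-1-ol
Conditions: LiBEt3H (2.5 equiv), THF, 0 °C, 7 added to the hydride; aq. NH4Cl
Reagents that add atoms: none
Why: SN2 displacement of the benzylic bromide by hydride, after the first equivalent has deprotonated the naphthol. Inverse addition keeps hydride in excess over the lithium naphtholate so that self-alkylation cannot compete, and the aryl bromide is inert at 0 °C.

Step 7
Reactants: 8 7-(benzyloxy)-8-bromo-3-methylnaphthalen-1-ol
Product: 9 7-(benzyloxy)-8-bromo-3-methylnaphthalen-1-yl methyl carbonate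
Conditions: ClCO2Me (1.3 equiv), Et3N, DMAP (cat.), CH2Cl2, 0 °C
Reagents that add atoms: methyl chloroformate, COC(=O)Cl
Why: O-Acylation of the naphthol with a chloroformate under nucleophilic catalysis. The carbonate places the future lactone carbonyl carbon on the peri oxygen.

Step 8
Reactants: 9 7-(benzyloxy)-8-bromo-3-methylnaphthalen-1-yl methyl carbonate
Product: 12 3-(benzyloxy)-7-methyl-2H-naphtho[1,8-bc]furan-2-one, via aryllithium 10 (not isolated), via hydroxy ester 11 (not isolated)
Conditions: t-BuLi (2.1 equiv), THF, −95 to −78 °C; aq. NH4Cl; then TsOH·H2O (cat.), toluene, 80 °C
Reagents that add atoms: none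
Why: Bromine–lithium exchange gives aryllithium 10, which attacks the carbonate on the neighbouring peri oxygen at once (anionic Fries-type O-to-C acyl transfer, a Parham-type cyclization) and leaves the lithium naphtholate of ester 11. This internal capture is faster than deprotonation of the benzylic OCH2 group. Acid then closes the peri lactone with loss of methanol, as 8-hydroxy-1-naphthoic acid derivatives do readily.

Step 9
Reactants: 13 3-methoxybenzoyl chloride; 14 2-(tert-butyldimethylsilyloxy)ethanamine
Product: 15 N-[2-(tert-butyldimethylsilyloxy)ethyl]-3-methoxybenzamide
Conditions: Et3N (1.5 equiv), CH2Cl2, 0 °C to rt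
Reagents that add atoms: none
Why: N-Acylation of a primary amine by an acid chloride with an amine base as acid scavenger. The silyl ether is untouched.

Step 10
Reactants: 15 N-[2-(tert-butyldimethylsilyloxy)ethyl]-3-methoxybenzamide; 12 3-(benzyloxy)-7-methyl-2H-naphtho[1,8-bc]furan-2-one
Product: 18 rac-3-[2-(benzyloxy)-8-hydroxy-6-methylnaphthalen-1-yl]-2-[2-(tert-butyldimethylsilyloxy)ethyl]-3-hydroxy-4-methoxyisoindolin-1-one, via dilithio amide 16 (not isolated), via keto amide 17 (not isolated)
Conditions: 15 (1.2 equiv), sec-BuLi (2.5 equiv), TMEDA (2.5 equiv), THF, −78 °C; then 12 (1.0 equiv), −78 to −20 °C; pH 7 phosphate buffer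
Reagents that add atoms: none
Why: sec-BuLi/TMEDA removes first the N–H and then the C2–H of 15, the one ring position flanked by both the lithium amidate and the methoxy group, so the metal sits on the carbon that has to carry the spiro centre (directed ortho-metalation, dianion 16). The aryllithium adds to the lactone carbonyl of 12, whose π-faces are open because the peri bridge holds the C=O in the naphthalene plane; the tetrahedral alkoxide then expels the peri naphtholate, which relieves the strain of the five-membered peri ring and gives diaryl ketone 17 as its dilithium salt. The amidate nitrogen adds to this ketone in a 5-exo-trig closure, and after the quench the ring–chain equilibrium lies on the side of hydroxylactam 18, as is usual for N-alkyl 2-aroylbenzamides. The closest known reaction type is the addition of ortho-lithiated secondary benzamides to esters, lactones and formamides to give 3-hydroxyisoindolinones. The carbinol stereocentre at C3 forms without control, as the racemate, which is acceptable because step 11 erases it by ionization. Metalation at C2 instead of C4 or C6 is secured by the cooperating amidate and methoxy groups. Single addition is secured because the ketone is released as a hindered dianion between amidate and naphtholate and is captured intramolecularly. The silyl and benzyl ethers tolerate the alkyllithium at −78 °C, and the neutral quench keeps 18 from closing to the racemic ketal before step 11.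

Step 11
Reactants: 18 rac-3-[2-(benzyloxy)-8-hydroxy-6-methylnaphthalen-1-yl]-2-[2-(tert-butyldimethylsilyloxy)ethyl]-3-hydroxy-4-methoxyisoindolin-1-one
Product: 19 (R)-3′-(benzyloxy)-2-[2-(tert-butyldimethylsilyloxy)ethyl]-7-methoxy-7′-methylspiro[isoindoline-1,2′-naphtho[1,8-bc]furan]-3-one
Conditions: 3,3′-bis(2,4,6-triisopropylphenyl)-1,1′-binaphthyl-2,2′-diyl hydrogen phosphate, TRIP (10 mol %, used as whichever enantiomer delivers the (R)-ketal), 4 Å MS, toluene, −20 °C; Et3N quench
Reagents that add atoms: none
Why: Proposed new method: the phosphoric acid protonates the tertiary hydroxyl of 18, water leaves, and a diaryl-substituted N-acyliminium ion forms as a contact ion pair with the chiral phosphate, which is also hydrogen-bonded to the peri naphthol; the naphthol oxygen closes 5-exo-trig on the iminium carbon, and because the iminium plane must stand perpendicular to the naphthalene for this closure, the two faces correspond to two rotamers about the naphthyl–carbon bond, between which the chiral anion selects, while reversible ionization and ring–chain tautomerism interconvert the enantiomers of 18. The closest known reaction types are the chiral-phosphoric-acid-catalysed additions of thiols, indoles and hydride donors to ketiminium ions generated from 3-aryl-3-hydroxyisoindolinones and the phosphoric-acid-catalysed enantioselective spiroketalization; closure of a peri naphthol on an N-alkyl acyliminium ion has not been shown. The silyl ether keeps the side-chain oxygen from closing to an oxazolidine, and the C2 oxygen is blocked as its benzyl ether.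

Step 12
Reactants: 19 (R)-3′-(benzyloxy)-2-[2-(tert-butyldimethylsilyloxy)ethyl]-7-methoxy-7′-methylspiro[isoindoline-1,2′-naphtho[1,8-bc]furan]-3-one
Product: 20 (R)-3′-(benzyloxy)-2-(2-hydroxyethyl)-7-methoxy-7′-methylspiro[isoindoline-1,2′-naphtho[1,8-bc]furan]-3-one
Conditions: Bu4NF (1.2 equiv), AcOH (1.2 equiv), THF, 0 °C to rt
Reagents that add atoms: none
Why: Fluoride-induced cleavage of the alkyl silyl ether, buffered so that neither acid (ketal ionization) nor free alkoxide is present. With the C3′ oxygen still benzylated, the ketal has no base-induced opening pathway, so the configuration is retained.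

Step 13
Reactants: 20 (R)-3′-(benzyloxy)-2-(2-hydroxyethyl)-7-methoxy-7′-methylspiro[isoindoline-1,2′-naphtho[1,8-bc]furan]-3-one
Product: 21 (R)-3′-hydroxy-2-(2-hydroxyethyl)-7-methoxy-7′-methylspiro[isoindoline-1,2′-naphtho[1,8-bc]furan]-3-one
Conditions: H2 (1 atm), 10% Pd/C, EtOAc, rt
Reagents that add atoms: none
Why: Hydrogenolysis of the aryl benzyl ether at its unhindered primary benzylic carbon under neutral conditions, which do not ionize the ketal. The spiro C–O bond is tertiary and buried between two ortho-substituted arenes, so it should be cleaved much more slowly.

## Compound list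

1 | 4-(benzyloxy)benzaldehyde | O=Cc1ccc(OCc2ccccc2)cc1 | starting material
2 | diethyl succinate | CCOC(=O)CCC(=O)OCC | starting material
3 | (E)-4-[4-(benzyloxy)phenyl]-3-(ethoxycarbonyl)but-3-enoic acid | CCOC(=O)/C(=C/c1ccc(OCc2ccccc2)cc1)CC(=O)O | intermediate
4 | ethyl 4-acetoxy-6-(benzyloxy)-2-naphthoate | CCOC(=O)c1cc(OC(C)=O)c2cc(OCc3ccccc3)ccc2c1 | intermediate
5 | ethyl 4-acetoxy-6-(benzyloxy)-5-bromo-2-naphthoate | CCOC(=O)c1cc(OC(C)=O)c2c(Br)c(OCc3ccccc3)ccc2c1 | intermediate
6 | 7-(benzyloxy)-8-bromo-3-(hydroxymethyl)naphthalen-1-ol | OCc1cc(O)c2c(Br)c(OCc3ccccc3)ccc2c1 | intermediate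
7 | 7-(benzyloxy)-8-bromo-3-(bromomethyl)naphthalen-1-ol | BrCc1cc(O)c2c(Br)c(OCc3ccccc3)ccc2c1 | intermediate
8 | 7-(benzyloxy)-8-bromo-3-methylnaphthalen-1-ol | Cc1cc(O)c2c(Br)c(OCc3ccccc3)ccc2c1 | intermediate
9 | 7-(benzyloxy)-8-bromo-3-methylnaphthalen-1-yl methyl carbonate | COC(=O)Oc1cc(C)cc2ccc(OCc3ccccc3)c(Br)c12 | intermediate
10 | 7-(benzyloxy)-8-lithio-3-methylnaphthalen-1-yl methyl carbonate (formed in the flask) | COC(=O)Oc1cc(C)cc2ccc(OCc3ccccc3)c([Li])c12 | intermediate
11 | methyl 2-(benzyloxy)-8-hydroxy-6-methyl-1-naphthoate (present as its lithium naphtholate, not isolated) | COC(=O)c1c(OCc2ccccc2)ccc2cc(C)cc(O)c12 | intermediate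
12 | 3-(benzyloxy)-7-methyl-2H-naphtho[1,8-bc]furan-2-one (lactone of 2-(benzyloxy)-8-hydroxy-6-methyl-1-naphthoic acid) | O=C1Oc2cc(C)cc3ccc(OCc4ccccc4)c1c23 | intermediate
13 | 3-methoxybenzoyl chloride | COc1cccc(C(Cl)=O)c1 | starting material
14 | 2-(tert-butyldimethylsilyloxy)ethanamine | NCCO[Si](C)(C)C(C)(C)C | starting material
15 | N-[2-(tert-butyldimethylsilyloxy)ethyl]-3-methoxybenzamide | COc1cccc(C(=O)NCCO[Si](C)(C)C(C)(C)C)c1 | intermediate
16 | N,2-dilithio-N-[2-(tert-butyldimethylsilyloxy)ethyl]-3-methoxybenzamide (formed in the flask) | COc1cccc(C(=O)N([Li])CCO[Si](C)(C)C(C)(C)C)c1[Li] | intermediate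
17 | 2-{[2-(benzyloxy)-8-hydroxy-6-methylnaphthalen-1-yl]carbonyl}-N-[2-(tert-butyldimethylsilyloxy)ethyl]-3-methoxybenzamide (present as its dilithium salt, not isolated) | COc1cccc(C(=O)NCCO[Si](C)(C)C(C)(C)C)c1C(=O)c1c(OCc2ccccc2)ccc2cc(C)cc(O)c12 | intermediate
18 | rac-3-[2-(benzyloxy)-8-hydroxy-6-methylnaphthalen-1-yl]-2-[2-(tert-butyldimethylsilyloxy)ethyl]-3-hydroxy-4-methoxyisoindolin-1-one | COc1cccc2c1C(O)(c1c(OCc3ccccc3)ccc3cc(C)cc(O)c13)N(CCO[Si](C)(C)C(C)(C)C)C2=O | intermediate
19 | (R)-3′-(benzyloxy)-2-[2-(tert-butyldimethylsilyloxy)ethyl]-7-methoxy-7′-methylspiro[isoindoline-1,2′-naphtho[1,8-bc]furan]-3-one | COc1cccc2c1[C@@]1(Oc3cc(C)cc4ccc(OCc5ccccc5)c1c34)N(CCO[Si](C)(C)C(C)(C)C)C2=O | intermediate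
20 | (R)-3′-(benzyloxy)-2-(2-hydroxyethyl)-7-methoxy-7′-methylspiro[isoindoline-1,2′-naphtho[1,8-bc]furan]-3-one | COc1cccc2c1[C@@]1(Oc3cc(C)cc4ccc(OCc5ccccc5)c1c34)N(CCO)C2=O | intermediate
21 | (R)-3′-hydroxy-2-(2-hydroxyethyl)-7-methoxy-7′-methylspiro[isoindoline-1,2′-naphtho[1,8-bc]furan]-3-one | COc1cccc2c1[C@@]1(Oc3cc(C)cc4ccc(O)c1c34)N(CCO)C2=O | target

## Step count and least certain steps

Total: 13 steps. Longest linear sequence: 12 steps (steps 1 to 8, then 10 to 13); the amide arm is one step (step 9).

**Step 11 (enantioselective closure).** Three processes can defeat it:
- closure of 18 without the catalyst (on silica or during the work-up of step 10), which delivers racemic ketal before the chiral acid acts;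
- closure that is faster than the interconversion of the two naphthyl rotamers and the two enantiomers of 18, so that the racemic composition of 18 is carried through;
- re-ionization of 19 by the acid after it has formed, which erodes the enantiomeric purity.

All three follow from the ease with which the diaryl-stabilised cation forms. Fallback by known chemistry, from 18 back to 19: 18 is closed with TsOH·H2O (cat.) in CH2Cl2 over 4 Å MS, an ordinary acid-promoted acyliminium N,O-ketalization, to the racemic ketal rac-3′-(benzyloxy)-2-[2-(tert-butyldimethylsilyloxy)ethyl]-7-methoxy-7′-methylspiro[isoindoline-1,2′-naphtho[1,8-bc]furan]-3-one F1. F1 is resolved by preparative chromatography on a chiral stationary phase to give 19. The unwanted (S)-enantiomer F2 is returned to F1 with the same acid, which racemizes it by reversible ionization, and is recycled.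

**Step 10 (key step).** The doubly flanked dianion may fail to add to the carbonyl of 12, which is itself flanked by the benzyloxy group. Proton abstraction at the benzylic OCH2 group, or consumption of 12 by residual sec-BuLi after incomplete C2 metalation, would then take over. The cause is the combination of high basicity, aggregation and steric demand of the dilithio species. Fallback, from 12 back to 18: the carbon–carbon bond is made with a less basic, fixed-site nucleophile and the nitrogen is brought in afterwards. Commercial methyl 2-iodo-3-methoxybenzoate (COC(=O)c1cccc(OC)c1I) undergoes iodine–magnesium exchange with i-PrMgCl·LiCl (THF, −40 °C), and the arylmagnesium reagent opens 12 to the keto ester methyl 2-{[2-(benzyloxy)-8-hydroxy-6-methylnaphthalen-1-yl]carbonyl}-3-methoxybenzoate F3. Heating F3 with amine 14 in toluene at 80 °C gives amide formation and closure onto the ketone, the usual conversion of 2-acylbenzoates to 3-hydroxyisoindolinones, and returns 18.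

**Step 8 (carbonate ring closure).** Attack of t-BuLi on the carbonate carbonyl, or deprotonation of the benzylic OCH2 group followed by a [1,2]-Wittig shift, may compete with the exchange, because the bromide is electron-rich and crowded. Fallback, from 8 directly to 12 without an organolithium: palladium-catalysed carbonylative lactonization of bromonaphthol 8 with Pd(OAc)2, Xantphos, CO (1 atm) and Et3N in toluene at 100 °C. Oxidative addition and CO insertion give an acylpalladium intermediate that is captured by the peri hydroxyl. No new compound is isolated.

**Step 13 (final hydrogenolysis).** Over-reduction, that is hydrogenolysis of the doubly benzylic spiro C–O bond with its aryloxy leaving group, or ionization of the ketal by acidic sites of the catalyst with loss of enantiomeric purity, may accompany debenzylation. Fallback, from 18 to 21 with the benzyl group removed before the ketal exists: hydrogenolysis of 18 (H2, 10% Pd/C, EtOAc) gives the naphthalenediol rac-3-(2,8-dihydroxy-6-methylnaphthalen-1-yl)-2-[2-(tert-butyldimethylsilyloxy)ethyl]-3-hydroxy-4-methoxyisoindolin-1-one F4. Closure with TRIP (the enantiomer that leads to the drawn configuration) as in step 11 gives the silyl ether (R)-2-[2-(tert-butyldimethylsilyloxy)ethyl]-3′-hydroxy-7-methoxy-7′-methylspiro[isoindoline-1,2′-naphtho[1,8-bc]furan]-3-one F5; only the peri hydroxyl can reach the cationic carbon in a five-membered ring, since the C2 hydroxyl would need a four-membered one. Bu4NF/AcOH in THF then gives 21.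

## Further compounds

F1 | step 11 | rac-3′-(benzyloxy)-2-[2-(tert-butyldimethylsilyloxy)ethyl]-7-methoxy-7′-methylspiro[isoindoline-1,2′-naphtho[1,8-bc]furan]-3-one | COc1cccc2c1C1(Oc3cc(C)cc4ccc(OCc5ccccc5)c1c34)N(CCO[Si](C)(C)C(C)(C)C)C2=O
F2 | step 11 | (S)-3′-(benzyloxy)-2-[2-(tert-butyldimethylsilyloxy)ethyl]-7-methoxy-7′-methylspiro[isoindoline-1,2′-naphtho[1,8-bc]furan]-3-one | COc1cccc2c1[C@]1(Oc3cc(C)cc4ccc(OCc5ccccc5)c1c34)N(CCO[Si](C)(C)C(C)(C)C)C2=O
F3 | step 10 | methyl 2-{[2-(benzyloxy)-8-hydroxy-6-methylnaphthalen-1-yl]carbonyl}-3-methoxybenzoate | COC(=O)c1cccc(OC)c1C(=O)c1c(OCc2ccccc2)ccc2cc(C)cc(O)c12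
F0 | step 8 | none | none
F4 | step 13 | rac-3-(2,8-dihydroxy-6-methylnaphthalen-1-yl)-2-[2-(tert-butyldimethylsilyloxy)ethyl]-3-hydroxy-4-methoxyisoindolin-1-one | COc1cccc2c1C(O)(c1c(O)ccc3cc(C)cc(O)c13)N(CCO[Si](C)(C)C(C)(C)C)C2=O
F5 | step 13 | (R)-2-[2-(tert-butyldimethylsilyloxy)ethyl]-3′-hydroxy-7-methoxy-7′-methylspiro[isoindoline-1,2′-naphtho[1,8-bc]furan]-3-one | COc1cccc2c1[C@@]1(Oc3cc(C)cc4ccc(O)c1c34)N(CCO[Si](C)(C)C(C)(C)C)C2=O
A1 | alternative 1 | methyl 2-{[2,8-bis(benzyloxy)-6-methylnaphthalen-1-yl]carbonyl}-3-methoxybenzoate | COC(=O)c1cccc(OC)c1C(=O)c1c(OCc2ccccc2)ccc2cc(C)cc(OCc3ccccc3)c12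
A2 | alternative 1 | methyl 2-{[2-(benzyloxy)-6-formyl-4-methylphenyl]ethynyl}-3-methoxybenzoate | COC(=O)c1cccc(OC)c1C#Cc1c(C=O)cc(C)cc1OCc1ccccc1
A3 | alternative 1 | benzyloxyethyne | C#COCc1ccccc1
A4 | alternative 2 | seven-membered keto lactone from 1-(benzyloxy)-11-methoxy-3-methylbenz[a]anthracene-7,12-dione with oxygen inserted between C6a and C7 | COc1cccc2c1C(=O)c1c(OC2=O)ccc2cc(C)cc(OCc3ccccc3)c12
A5 | alternative 2 | 1-(benzyloxy)-11-methoxy-3-methylbenz[a]anthracene-7,12-dione | COc1cccc2c1C(=O)c1c(C2=O)ccc2cc(C)cc(OCc3ccccc3)c12
A6 | alternative 3 | (R)-3′-(benzyloxy)-2-[2-(tert-butyldimethylsilyloxy)ethyl]-7-methoxy-7′-methylspiro[isoindoline-1,2′-naphtho[1,8-bc]furan]-3-one (identical with 19) | COc1cccc2c1[C@@]1(Oc3cc(C)cc4ccc(OCc5ccccc5)c1c34)N(CCO[Si](C)(C)C(C)(C)C)C2=O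
A7 | alternative 3 | N-[2-(tert-butyldimethylsilyloxy)ethyl]-3-(benzyloxy)-2-(3-methoxyfuran-2-yl)-7-methyl-2H-naphtho[1,8-bc]furan-2-amine, same spatial arrangement at the ketal carbon as in 19 | COc1ccoc1[C@@]1(Oc2cc(C)cc3ccc(OCc4ccccc4)c1c23)NCCO[Si](C)(C)C(C)(C)C
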